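**Retrosynthetic overview**

- The target is the all-cis (1R,2R,3R) indane. It is reached by six-fold O-demethylation of ketone 12, which comes from the all-cis acid 9 by a base-free acyl Negishi coupling.
- The all-cis C1/C2/C3 triad comes from syn-hydrogenation of the tetrasubstituted indene 8 on the face opposite to its one existing aryl-bearing stereocentre.
- Indene 8 is assembled in one operation by a formal [3+2] annulation. An aryl diazoacetate supplies C1, C7a and C3a; a diarylalkyne supplies C2 and C3. The bonds C1–C2 and C3–C3a are formed.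
- Enabling feature: C3a of the fused benzene ring A is ortho to the C4 oxygen and para to the C6 oxygen, so it captures a carbenoid at C3. The para-oxygenated aryl ring on C2 steers the opening of the transient cyclopropene so that C3 becomes that carbenoid.
- Ring order: all benzene rings are bought. A three-membered ring is formed and opened in step 4, where the five-membered ring closes; no other ring is built.

Key step: step 4

Remark: the SMILES fixes the (1R,2R,3R) isomer, in which the aroyl group at C1 and the aryl groups at C2 and C3 all lie on one face of the five-membered ring; the route is built for this all-cis arrangement, with the six phenols carried as methyl ethers.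

Assumption: the sense of induction of the chiral gold complex in step 4 cannot be predicted with confidence; the ligand enantiomer is the one that gives the configuration drawn for 8, as judged from the first run.

**Route**

Step 1
Reactants: 1 3,5-dimethoxyphenylacetic acid
Product: 2 benzyl 2-(3,5-dimethoxyphenyl)acetate
Conditions: BnBr, K2CO3, DMF, 25 °C
Reagents that add atoms: benzyl bromide, BrCc1ccccc1
Why: SN2 O-alkylation of the carboxylate gives the benzyl ester, chosen because it is later removed by the same hydrogenation that sets the stereotriad.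

Step 2
Reactants: 2 benzyl 2-(3,5-dimethoxyphenyl)acetate
Product: 3 benzyl 2-diazo-2-(3,5-dimethoxyphenyl)acetate
Conditions: p-ABSA, DBU, MeCN, 0 → 25 °C
Reagents that add atoms: 4-acetamidobenzenesulfonyl azide (p-ABSA), CC(=O)Nc1ccc(cc1)S(=O)(=O)N=[N+]=[N-]
Why: Regitz diazo transfer to the benzylic ester enolate is the standard entry to aryl diazoacetates and tolerates the ester and the methyl ethers.

Step 3
Reactants: 4 1-iodo-3,5-dimethoxybenzene; 5 1-ethynyl-4-methoxybenzene
Product: 6 1,3-dimethoxy-5-[(4-methoxyphenyl)ethynyl]benzene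
Conditions: PdCl2(PPh3)2 (2 mol%), CuI (4 mol%), Et3N, THF, 50 °C
Reagents that add atoms: none
Why: Sonogashira coupling of an aryl iodide with a terminal arylalkyne gives the unsymmetrical diarylalkyne directly.

Step 4
Reactants: 3 benzyl 2-diazo-2-(3,5-dimethoxyphenyl)acetate; 6 1,3-dimethoxy-5-[(4-methoxyphenyl)ethynyl]benzene
Product: 8 benzyl (1S)-1-(3,5-dimethoxyphenyl)-5,7-dimethoxy-2-(4-methoxyphenyl)-1H-indene-3-carboxylate, via triarylcyclopropene ester 7 (not isolated)
Conditions: AgOTf (10 mol%), 4 Å MS, CH2Cl2, 0 °C, slow addition of 3 to 6; then (DTBM-SEGPHOS)(AuCl)2 (5 mol%, its enantiomer chosen for (1S)-8), 0 → 35 °C; neutral work-up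
Reagents that add atoms: none
Why: Proposed new method: the silver carbene formed from 3 by loss of N2 cyclopropenates alkyne 6 to 7, and the cationic gold complex then attacks the cyclopropene carbon that bears the 3,5-dimethoxyphenyl ring, because the 4-methoxyphenyl ring stabilises the charge building up on the other carbon, so that the bond between the aurated carbon and the quaternary carbon opens to an aurated allyl cation (gold vinylcarbene). Its gold-bearing terminus is attacked by the ortho carbon of ring A, which is ortho to one OMe and para to the other, in a 4π (Nazarov-type) closure of the aryl-pentadienyl cation that forms the five-membered ring, and rearomatisation with retentive protodeauration should give 8. The closest known reaction types are the copper-catalysed formal [3+2] annulation of aryl diazoacetates with alkynes to indenes, the silver-catalysed cyclopropenation of internal alkynes and the gold-catalysed isomerisation of 3-arylcyclopropene-3-carboxylates to indenes; the unsymmetrical diarylalkyne and the enantioselective version are new. The stereocentre of 8 is created at the gold-bound carbon during C–C bond formation and is controlled by the chiral bisphosphine on gold, the only chiral element present. The step needs three selectivities: the sense of ring opening (secured by the donor gap between the para-methoxyphenyl and the meta,meta-dimethoxyphenyl ring), closure onto ring A and not onto the ester oxygen (ring A is by far the better nucleophile), and the enantioface (ligand).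

Step 5
Reactants: 8 benzyl (1S)-1-(3,5-dimethoxyphenyl)-5,7-dimethoxy-2-(4-methoxyphenyl)-1H-indene-3-carboxylate
Product: 9 (1R,2R,3R)-3-(3,5-dimethoxyphenyl)-4,6-dimethoxy-2-(4-methoxyphenyl)-2,3-dihydro-1H-indene-1-carboxylic acid
Conditions: H2 (5 bar), 10% Pd/C, EtOAc, 25 °C
Reagents that add atoms: none
Why: Heterogeneous syn-hydrogenation (with hydrogenolysis of the benzyl ester) should deliver both hydrogens to the tetrasubstituted double bond from the face opposite to the 3,5-dimethoxyphenyl group on the sp3 carbon, so that this one stereocentre sets the two new ones and the carboxyl and both aryl groups end up all cis, as is usual for 1-aryl-1H-indene carboxylates.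

Step 6
Reactants: 9 (1R,2R,3R)-3-(3,5-dimethoxyphenyl)-4,6-dimethoxy-2-(4-methoxyphenyl)-2,3-dihydro-1H-indene-1-carboxylic acid; 10 (4-methoxyphenyl)zinc iodide
Product: 12 [(1R,2R,3R)-3-(3,5-dimethoxyphenyl)-4,6-dimethoxy-2-(4-methoxyphenyl)-2,3-dihydro-1H-inden-1-yl](4-methoxyphenyl)methanone, via acid chloride 11 (not isolated)
Conditions: 1-chloro-N,N,2-trimethylprop-1-en-1-amine, CH2Cl2, 0 → 25 °C; evaporate; then 10, Pd(PPh3)4 (5 mol%), THF, 0 → 25 °C
Reagents that add atoms: 1-chloro-N,N,2-trimethylprop-1-en-1-amine, CC(C)=C(Cl)N(C)C (supplies the chlorine of 11 only)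
Why: Acid chloride formation with the α-chloroenamine releases neither HCl nor base, and the Negishi acylation with a weakly basic arylzinc reagent should give the aryl ketone without enolising the cis-configured C1.

Step 7
Reactants: 12 [(1R,2R,3R)-3-(3,5-dimethoxyphenyl)-4,6-dimethoxy-2-(4-methoxyphenyl)-2,3-dihydro-1H-inden-1-yl](4-methoxyphenyl)methanone
Product: 13 (4-hydroxyphenyl)[(1R,2R,3R)-3-(3,5-dihydroxyphenyl)-4,6-dihydroxy-2-(4-hydroxyphenyl)-2,3-dihydro-1H-inden-1-yl]methanone
Conditions: BBr3 (12 equiv), CH2Cl2, −78 → 0 °C; MeOH then H2O at −78 °C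
Reagents that add atoms: none
Why: BBr3 cleavage of the six aryl methyl ethers runs without base, and the low temperature and cold quench are meant to limit Lewis-acid-mediated enolisation at C1, the one stereocentre at risk.

**Compound list**

1 | 3,5-dimethoxyphenylacetic acid | COc1cc(CC(=O)O)cc(OC)c1 | starting material
2 | benzyl 2-(3,5-dimethoxyphenyl)acetate | COc1cc(CC(=O)OCc2ccccc2)cc(OC)c1 | intermediate
3 | benzyl 2-diazo-2-(3,5-dimethoxyphenyl)acetate | COc1cc(cc(OC)c1)C(=[N+]=[N-])C(=O)OCc1ccccc1 | intermediate
4 | 1-iodo-3,5-dimethoxybenzene | COc1cc(I)cc(OC)c1 | starting material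
5 | 1-ethynyl-4-methoxybenzene | COc1ccc(cc1)C#C | starting material
6 | 1,3-dimethoxy-5-[(4-methoxyphenyl)ethynyl]benzene | COc1ccc(cc1)C#Cc1cc(OC)cc(OC)c1 | intermediate
7 | benzyl 1,2-bis(3,5-dimethoxyphenyl)-3-(4-methoxyphenyl)cycloprop-2-ene-1-carboxylate (either configuration at C1; the centre is lost on ring opening; not isolated) | COc1ccc(cc1)C1=C(c2cc(OC)cc(OC)c2)C1(C(=O)OCc1ccccc1)c1cc(OC)cc(OC)c1 | intermediate
8 | benzyl (1S)-1-(3,5-dimethoxyphenyl)-5,7-dimethoxy-2-(4-methoxyphenyl)-1H-indene-3-carboxylate | O=C(OCc1ccccc1)C1=C(c2ccc(OC)cc2)[C@H](c2cc(OC)cc(OC)c2)c2c(OC)cc(OC)cc21 | intermediate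
9 | (1R,2R,3R)-3-(3,5-dimethoxyphenyl)-4,6-dimethoxy-2-(4-methoxyphenyl)-2,3-dihydro-1H-indene-1-carboxylic acid (all cis) | O=C(O)[C@H]1c2cc(OC)cc(OC)c2[C@@H](c2cc(OC)cc(OC)c2)[C@H]1c1ccc(OC)cc1 | intermediate
10 | (4-methoxyphenyl)zinc iodide (THF solution) | COc1ccc([Zn]I)cc1 | starting material
11 | (1R,2R,3R)-3-(3,5-dimethoxyphenyl)-4,6-dimethoxy-2-(4-methoxyphenyl)-2,3-dihydro-1H-indene-1-carbonyl chloride (not isolated) | O=C(Cl)[C@H]1c2cc(OC)cc(OC)c2[C@@H](c2cc(OC)cc(OC)c2)[C@H]1c1ccc(OC)cc1 | intermediate
12 | [(1R,2R,3R)-3-(3,5-dimethoxyphenyl)-4,6-dimethoxy-2-(4-methoxyphenyl)-2,3-dihydro-1H-inden-1-yl](4-methoxyphenyl)methanone | O=C(c1ccc(OC)cc1)[C@H]1c2cc(OC)cc(OC)c2[C@@H](c2cc(OC)cc(OC)c2)[C@H]1c1ccc(OC)cc1 | intermediate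
13 | (4-hydroxyphenyl)[(1R,2R,3R)-3-(3,5-dihydroxyphenyl)-4,6-dihydroxy-2-(4-hydroxyphenyl)-2,3-dihydro-1H-inden-1-yl]methanone | O=C(c1ccc(O)cc1)[C@H]1c2cc(O)cc(O)c2[C@@H](c2cc(O)cc(O)c2)[C@H]1c1ccc(O)cc1 | target

**Step count and risks**

Total steps: 7. Longest linear sequence: 6 steps (1 → 2 → 3 → 8 → 9 → 12 → 13).

Steps most likely to fail:

1. Step 4 (Proposed new method). What may go wrong: weak enantioface control in the ring closure; loss of enantiomeric purity if the proton is delivered to the far end of the allylgold intermediate; ring opening in the wrong sense; or closure through the ester oxygen. Fallback, setting out from 3 and 6: the cascade is run with achiral catalysts (AgOTf, CH2Cl2, then Ph3PAuCl) to the racemic indene ester F1. Preparative SFC on a chiral stationary phase gives 8. The unwanted (1R)-indene ester F2 is racemised with catalytic DBU in toluene through the indenide and recycled. The route is rejoined at 8.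

2. Step 7. What may go wrong: epimerisation at C1 by Lewis-acid-mediated enolisation during demethylation, which would lead to the more stable 1,2-trans isomer. Fallback, setting out from 12: the demethylation is run as in step 7, giving 13 mixed with its C1 epimer, the (1S,2R,3R)-hexaphenol F4. The crude mixture is silylated (TBSCl, imidazole, DMF) to the hexakis(tert-butyldimethylsilyl) ether of 13 F5 and its C1 epimer F6. KN(SiMe3)2 (THF, −78 °C) converts both into one potassium enolate F7. Kinetic protonation with AcOH at −78 °C, from the face opposite to the two cis aryl groups, should return F5 alone. Buffered desilylation (HF·pyridine, pyridine/THF, 0 °C) then gives 13, where the route ends.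

3. Step 5. What may go wrong: stalling of the hydrogenation at the crowded tetrasubstituted double bond, or double-bond migration on the metal surface before reduction, which would erode enantiomeric and diastereomeric purity. Fallback, setting out from 8: the benzyl ester alone is cleaved by transfer hydrogenolysis (Pd/C, 1,4-cyclohexadiene, EtOH, 25 °C) to the (1S)-indene acid F3. F3 is then hydrogenated homogeneously under carboxylate direction with a chiral iridium spiro phosphine–oxazoline complex of the kind used for tetrasubstituted α,β-unsaturated acids ([Ir(cod)(SIPHOX)]B[3,5-(CF3)2C6H3]4, H2 10 bar, Cs2CO3 0.5 equiv, MeOH), with the ligand antipode matched to the substrate's own facial preference. The route is rejoined at 9.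

**Further compounds**

F1 | step 4 | racemic benzyl 1-(3,5-dimethoxyphenyl)-5,7-dimethoxy-2-(4-methoxyphenyl)-1H-indene-3-carboxylate | O=C(OCc1ccccc1)C1=C(c2ccc(OC)cc2)C(c2cc(OC)cc(OC)c2)c2c(OC)cc(OC)cc21
F2 | step 4 | benzyl (1R)-1-(3,5-dimethoxyphenyl)-5,7-dimethoxy-2-(4-methoxyphenyl)-1H-indene-3-carboxylate | O=C(OCc1ccccc1)C1=C(c2ccc(OC)cc2)[C@@H](c2cc(OC)cc(OC)c2)c2c(OC)cc(OC)cc21
F3 | step 5 | (1S)-1-(3,5-dimethoxyphenyl)-5,7-dimethoxy-2-(4-methoxyphenyl)-1H-indene-3-carboxylic acid | O=C(O)C1=C(c2ccc(OC)cc2)[C@H](c2cc(OC)cc(OC)c2)c2c(OC)cc(OC)cc21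
F4 | step 7 | (4-hydroxyphenyl)[(1S,2R,3R)-3-(3,5-dihydroxyphenyl)-4,6-dihydroxy-2-(4-hydroxyphenyl)-2,3-dihydro-1H-inden-1-yl]methanone (C1 epimer of 13) | O=C(c1ccc(O)cc1)[C@@H]1c2cc(O)cc(O)c2[C@@H](c2cc(O)cc(O)c2)[C@H]1c1ccc(O)cc1
F5 | step 7 | hexakis(tert-butyldimethylsilyl) ether of 13 (all cis) | O=C(c1ccc(O[Si](C)(C)C(C)(C)C)cc1)[C@H]1c2cc(O[Si](C)(C)C(C)(C)C)cc(O[Si](C)(C)C(C)(C)C)c2[C@@H](c2cc(O[Si](C)(C)C(C)(C)C)cc(O[Si](C)(C)C(C)(C)C)c2)[C@H]1c1ccc(O[Si](C)(C)C(C)(C)C)cc1
F6 | step 7 | hexakis(tert-butyldimethylsilyl) ether of F4 (C1 epimer of F5) | O=C(c1ccc(O[Si](C)(C)C(C)(C)C)cc1)[C@@H]1c2cc(O[Si](C)(C)C(C)(C)C)cc(O[Si](C)(C)C(C)(C)C)c2[C@@H](c2cc(O[Si](C)(C)C(C)(C)C)cc(O[Si](C)(C)C(C)(C)C)c2)[C@H]1c1ccc(O[Si](C)(C)C(C)(C)C)cc1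
F7 | step 7 | potassium enolate of F5 and F6 (C1 trigonal, C2 and C3 as in 13, enolate geometry not specified) | [K+].[O-]C(c1ccc(O[Si](C)(C)C(C)(C)C)cc1)=C1c2cc(O[Si](C)(C)C(C)(C)C)cc(O[Si](C)(C)C(C)(C)C)c2[C@@H](c2cc(O[Si](C)(C)C(C)(C)C)cc(O[Si](C)(C)C(C)(C)C)c2)[C@H]1c1ccc(O[Si](C)(C)C(C)(C)C)cc1
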